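# Proposed synthesis of (2S)-2-[4-(geranyloxy)phenyl]-7-hydroxychroman-4-one (26)

Flavanone numbering is used throughout (O1, C2, C3, C4, C4a, C5–C8, C8a). "Geranyl" means (2E)-3,7-dimethylocta-2,6-dien-1-yl.

## The problem

Target 26 is a (2S)-flavanone. Ring C (O1, C2, C3, C4, C4a, C8a) is a dihydropyranone fused through C4a–C8a to the resorcinol-type ring A, which carries a free hydroxyl at C7. Ring B sits on C2 and bears a geranyl ether para to it.

C2 is the only stereocentre, so nothing in the molecule can relay chirality to it and a reagent must set it. Once set it is exposed on two sides. Beside the C4 ketone it epimerises under base by retro-oxa-Michael opening to the 2'-hydroxychalcone. As a p-alkoxybenzylic ether carbon it can also ionise under acid.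

The geranyl aryl ether excludes hydrogenation, strong Brønsted or Lewis acids, electrophilic oxidants and short-wavelength light. Protecting groups that leave only with acid or hydrogen are therefore poor choices, and the C7 phenol is best unveiled late and unprotected.

The feature that opens a non-classical approach is the pattern of ring A: oxygen at C7 and C8a (meta), the C4 carbon on C4a para to the C7 hydroxyl, and hydrogen at C5, C6 and C8. A vinylketene–alkynyl ether benzannulation gives exactly this pattern. The ketene carbon becomes C7–OH, the alkyne carbons become C8 and C8a, the ketene α-carbon becomes C4a and the vinyl carbons become C5 and C6. Because the oxygen on C8a is the ring oxygen O1, an alkynyl ether tethered through C2–C3–C4 to the ketene should close ring C in the same event.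

## Retrosynthesis

**26 back to 24 (no skeletal bond cut).** The C4 ketone is taken back through diol 25 to the silyl-protected carbinol 24. The benzannulation needs C4 sp3: a C4 ketone would turn the ketene into an acylketene, which reacts with ynol ethers as a heterodiene, and would give the diazo carbon two acyl groups that could migrate. A silyl ether is preferred to an ester because, once ring A is aromatic, C4–O is p-hydroxybenzylic and an acyloxy group there would leave as a quinone methide forms. The forward steps are fluoride cleavage and a neutral benzylic oxidation, so the ketone that makes C2 base-labile appears only at the end.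

**24 back to 19 (rings A and C).** Four bonds are cut together: C4a–C8a (ring C), C7–C8 and C6–C7 (ring A) and, as a retro-Wolff step, C4a–C5. The last returns the vinyl group to the carbonyl carbon C7 and makes C4a a diazo carbon. Cutting only O1–C8a or only C2–O1 would leave a resorcinol to be bought and would form or stress the C2–O bond late. Cutting ring A alone (an intermolecular benzannulation) would leave ring C to be closed afterwards at that same labile bond. In 19 the C2–O1 bond already exists and takes no part in bond breaking. The precursor is an acyclic chain whose only stereocentre of consequence is a benzylic carbinol carbon. The forward reaction must make the vinyl shift faster than hydride shift from C4, make the ketene (20) add to the ynol ether with C8 on C7 and C8a on C4a (giving 21), and let the electrocyclic opening and closure (22, 23) run to the phenol.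

**19 back to 13 and 16 (C4–C4a).** The silyl ether is removed to give 18, and the C4–C4a bond is cut as an aldol-type addition of the lithiated diazo enone 17 to aldehyde 13. One bond formation installs the C4 oxygen and attaches the complete diazo enone. The alternative (aldol with a ketone enolate, then diazo transfer at a hindered methylene) costs steps. The forward reaction must add to a base-sensitive aldehyde without enolising it. The configuration at C4 does not matter.

**16 back to 14 (C=N2).** The diazo group is removed, leaving methyl vinyl ketone 14. Activation of the methyl group as its trifluoroacetyl derivative 15 followed by diazo transfer is the established way to α'-diazo enones.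

**13 back to 7 and 8 (O1–C8a).** Aldehyde 13 comes from alcohol 12 and its silyl ether 11. The ynol ether bond O1–C8a is cut to the secondary alcohol 7 and trichloroethylene 8, which supplies C8a and C8 by way of 9 and 10. This strongly basic step has to precede every diazo and enone intermediate. A triisopropylsilyl group guards the primary oxygen because a smaller silyl group would migrate to the neighbouring potassium alkoxide. The O–C2 bond is not touched, so the configuration passes through.

**7 back to 4 (the C2 stereocentre).** Silyl ether 7 comes from diol 6, diol 6 from hydroxy ester 5, and 5 from β-keto ester 4 by asymmetric transfer hydrogenation. This puts the only reagent-controlled step early, on a simple aryl ketone, where the selectivity is most predictable and the alkenes are inert.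

**4 back to 1 and 2 (C3–C4 and the geranyl C–O bond).** Claisen carbomethoxylation of ketone 3 adds C4. Ketone 3 is the geranyl ether of 4'-hydroxyacetophenone 1, made with geranyl bromide 2. Alkylating first means the ring B oxygen never needs a protecting group.

## Roads not taken

**Alternative 1:** hetero-Diels–Alder reaction on a dihydro ring A. The cut is C2–C3 and O1–C8a. Diene A2, a cyclohexadiene carrying two trimethylsilyloxy groups, would react with 4-(geranyloxy)benzaldehyde A3 under Ti(OiPr)4 (tetravalent titanium) and BINOL. Acid would then expel silanol to give enone A1, and ring A would be dehydrogenated and its methoxymethyl ether removed.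

- Merits: convergent, C2 is set catalytically in the ring-forming step, and A3 is one step from 2. It should be several steps shorter than the chosen route.
- Weak points: A3 is an electron-rich, sluggish heterodienophile. The reacting diene terminus C8a is fully substituted and part of a ring, a diene class for which titanium–BINOL control is not established, and a stepwise Mukaiyama-aldol pathway would erode the selectivity. A1 is a vinylogous ester that can open by β-elimination at C2–O1 under the acid used to expel silanol.
- Late steps: aromatisation needs an oxidant that dehydrogenates C5–C6 but spares the geranyl alkenes and does not go on to the flavone. Acetal removal needs acid at a p-alkoxybenzylic centre.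
- Comparison: this road is shorter and more convergent. Against that, the chosen plan fixes C2 by a dependable ketone reduction before any uncertain step, and it delivers ring A at the aromatic level with a free phenol, with no oxidation or acid afterwards.

**Alternative 2:** copper-catalysed aryl ether closure of a chiral diol. Only O1–C8a is cut. Diol A5 would be closed with CuI (monovalent copper), a phenanthroline ligand and Cs2CO3 to give flavan-4-ol A4, followed by desilylation and oxidation at C4.

- Merits: every step is a known reaction type, the C2–O bond is never broken so the configuration is retained, and ring A is bought.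
- Weak points: A5 needs an ortho-bromoaryl ketone or aldehyde partner and a diastereoselective reduction. The closure runs hot and basic with an aryl silyl ether present, and oxidation of the secondary alkoxide on copper and dehalogenation are the usual side paths.
- Comparison: this road is the more secure one and is probably no longer than the chosen route. The chosen plan offers in return that both rings arise in one operation from an acyclic chain, that no halogenated resorcinol and no transition metal are needed, and that the approach would extend to ring A patterns for which no such resorcinol exists. Because it is safer, its logic is kept as the fallback for step 12.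

**Alternative 3:** aryne annulation with the β-hydroxy ester. The cut is O1–C8a and C4–C4a. Fluoride would release the aryne from silyl triflate A7, the alkoxide of hydroxy ester 5 would attack C8a, and the aryl anion at C4a would close on the ester to give bromo flavanone A6.

- Merits: the shortest road. It uses 5 directly and forms ring C in one step.
- Weak points: regiocontrol rests on an extra bromine at C5. This has to be removed reductively in the presence of two trisubstituted alkenes and an aryl ketone, and hydrogenolysis is excluded. The free alkoxide of a β-hydroxy ester is prone to retro-aldol cleavage and β-elimination. A6 is formed under basic fluoride, the very conditions that open flavanones to chalcones and erase C2. A7 needs several steps, and the acetal must again leave with acid.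
- Comparison: it is more convergent and shorter. The chosen plan counters that C2 never sits beside a ketone under base and that no superfluous atoms (Br, acetal) have to be removed.

Key step: step 12

Assumption: the (S,S)-configured catalyst of step 3 is taken to give the S carbinol as it does with aryl methyl ketones (the enantiomeric catalyst would be used if the sense proved opposite), and the C4 carbinol centre formed in step 10 is carried as a mixture of epimers until it is oxidised in step 14.

## Route

Step 1
Reactants: 1 4'-hydroxyacetophenone; 2 geranyl bromide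
Product: 3 1-[4-(geranyloxy)phenyl]ethan-1-one
Conditions: K2CO3, acetone, reflux
Reagents that add atoms: none
Why: Williamson ether synthesis; the phenoxide of 1 displaces the primary allylic bromide of 2 in an SN2 reaction with the (2E) geometry unchanged, and the ring B oxygen then needs no protecting group.

Step 2
Reactants: 3 1-[4-(geranyloxy)phenyl]ethan-1-one
Product: 4 methyl 3-[4-(geranyloxy)phenyl]-3-oxopropanoate
Conditions: NaH, (MeO)2CO, THF, reflux; then AcOH, H2O, 0 °C
Reagents that add atoms: dimethyl carbonate, COC(=O)OC
Why: Crossed Claisen condensation of the methyl ketone enolate with dimethyl carbonate, driven by deprotonation of the β-keto ester formed; it joins the future C4 to C3.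

Step 3
Reactants: 4 methyl 3-[4-(geranyloxy)phenyl]-3-oxopropanoate
Product: 5 methyl (3S)-3-[4-(geranyloxy)phenyl]-3-hydroxypropanoate
Conditions: RuCl[(S,S)-TsDPEN](p-cymene) (1 mol %), HCO2H/Et3N (5:2), 35 °C
Reagents that add atoms: none
Why: Noyori asymmetric transfer hydrogenation; the divalent ruthenium hydride bearing the (S,S)-N-tosyl-1,2-diphenylethylenediamine ligand delivers hydride to one face of the aryl ketone through the six-membered outer-sphere transition state, with the substrate arene against the p-cymene ligand, which should set the 3S carbinol (the future C2). The ester and the isolated alkenes are inert to this catalyst.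

Step 4
Reactants: 5 methyl (3S)-3-[4-(geranyloxy)phenyl]-3-hydroxypropanoate
Product: 6 (1S)-1-[4-(geranyloxy)phenyl]propane-1,3-diol
Conditions: LiBH4, THF, 0 °C to rt; then H2O
Reagents that add atoms: none
Why: Chemoselective ester reduction by LiBH4, assisted by the neighbouring hydroxyl; the stereocentre is not involved.

Step 5
Reactants: 6 (1S)-1-[4-(geranyloxy)phenyl]propane-1,3-diol
Product: 7 (1S)-1-[4-(geranyloxy)phenyl]-3-(triisopropylsilyloxy)propan-1-ol
Conditions: i-Pr3SiCl, imidazole, DMF, 0 °C
Reagents that add atoms: triisopropylsilyl chloride, CC(C)[Si](Cl)(C(C)C)C(C)C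
Why: Silyl ether formation, selective for the primary hydroxyl on steric grounds; the bulky triisopropylsilyl group resists base-induced 1,5 oxygen-to-oxygen migration in step 6 and leaves with fluoride.

Step 6
Reactants: 7 (1S)-1-[4-(geranyloxy)phenyl]-3-(triisopropylsilyloxy)propan-1-ol; 8 trichloroethylene
Product: 11 {(3S)-3-(ethynyloxy)-3-[4-(geranyloxy)phenyl]propoxy}triisopropylsilane, via dichlorovinyl ether 9 (not isolated), via lithium acetylide 10 (not isolated)
Conditions: KH, THF, 0 °C; 8, rt; then n-BuLi, −78 to −40 °C; MeOH, −78 °C
Reagents that add atoms: none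
Why: Ynol ether synthesis from an alkoxide and trichloroethylene; KH generates dichloroacetylene in the flask, the potassium alkoxide adds anti to give 9, and n-BuLi eliminates HCl and exchanges the remaining chlorine for lithium to give 10, which is protonated. The O–C bond at the stereocentre is never broken, so the S configuration is retained.

Step 7
Reactants: 11 {(3S)-3-(ethynyloxy)-3-[4-(geranyloxy)phenyl]propoxy}triisopropylsilane
Product: 12 (3S)-3-(ethynyloxy)-3-[4-(geranyloxy)phenyl]propan-1-ol
Conditions: Bu4NF, THF, 0 °C; then H2O
Reagents that add atoms: none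
Why: Fluoride cleavage of the silyl ether under basic, acid-free conditions that the ynol ether tolerates; the alcohol is kept cold and free of acid so that the hydroxyl does not add to the ynol ether.

Step 8
Reactants: 12 (3S)-3-(ethynyloxy)-3-[4-(geranyloxy)phenyl]propan-1-ol
Product: 13 (3S)-3-(ethynyloxy)-3-[4-(geranyloxy)phenyl]propanal
Conditions: Dess–Martin periodinane, pyridine, CH2Cl2, 0 °C
Reagents that add atoms: none
Why: Dess–Martin oxidation buffered with pyridine, so that neither free acetic acid (addition to the ynol ether) nor a strong base (β-elimination of the ynolate from the aldehyde) is present; the aldehyde is used at once.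

Step 9
Reactants: 14 methyl vinyl ketone
Product: 16 1-diazobut-3-en-2-one, via trifluoroacetyl diketone 15 (not isolated)
Conditions: LiN(SiMe3)2, THF, −78 °C; CF3CO2CH2CF3; aq. HCl work-up; then MsN3, Et3N, H2O, MeCN, rt
Reagents that add atoms: methanesulfonyl azide, CS(=O)(=O)N=[N+]=[N-] (the two diazo nitrogens); 2,2,2-trifluoroethyl trifluoroacetate, O=C(OCC(F)(F)F)C(F)(F)F (trifluoroacetyl group of 15 only, lost again)
Why: Detrifluoroacetylative diazo transfer; kinetic deprotonation of the methyl group of 14 (inverse addition at −78 °C to suppress Michael polymerisation), C-trifluoroacetylation to crude 15, then diazo transfer from MsN3 with loss of the trifluoroacetyl group. This is the established access to α'-diazo enones.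

Step 10
Reactants: 16 1-diazobut-3-en-2-one; 13 (3S)-3-(ethynyloxy)-3-[4-(geranyloxy)phenyl]propanal
Product: 18 (7S)-4-diazo-7-(ethynyloxy)-7-[4-(geranyloxy)phenyl]-5-hydroxyhept-1-en-3-one (both C5 epimers), via lithiated diazo enone 17 (not isolated)
Conditions: LiN(SiMe3)2, THF, −78 °C; then 13, −78 °C; aq. NH4Cl, −78 °C
Reagents that add atoms: none
Why: Aldol-type addition of a lithiated α-diazo ketone to an aldehyde, forming C4–C4a; deprotonation turns the enone into a dienolate that is no longer a Michael acceptor, and the stabilised anion should add to the aldehyde faster than it enolises it. The new carbinol centre (future C4) forms without control and needs none, because it becomes the ketone.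

Step 11
Reactants: 18 (7S)-4-diazo-7-(ethynyloxy)-7-[4-(geranyloxy)phenyl]-5-hydroxyhept-1-en-3-one (both C5 epimers)
Product: 19 (7S)-5-(tert-butyldimethylsilyloxy)-4-diazo-7-(ethynyloxy)-7-[4-(geranyloxy)phenyl]hept-1-en-3-one (both C5 epimers)
Conditions: t-BuMe2SiOTf, 2,6-lutidine, CH2Cl2, −78 °C
Reagents that add atoms: tert-butyldimethylsilyl trifluoromethanesulfonate, CC(C)(C)[Si](C)(C)OS(=O)(=O)C(F)(F)F
Why: Silylation of a hindered secondary alcohol with a silyl triflate and a hindered pyridine base at low temperature; this avoids amine conjugate addition to the vinyl ketone and removes the hydroxyl before it can add to the enone. The silyl ether keeps C4 sp3 and is a poor leaving group.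

Step 12
Reactants: 19 (7S)-5-(tert-butyldimethylsilyloxy)-4-diazo-7-(ethynyloxy)-7-[4-(geranyloxy)phenyl]hept-1-en-3-one (both C5 epimers)
Product: 24 (2S)-4-(tert-butyldimethylsilyloxy)-2-[4-(geranyloxy)phenyl]chroman-7-ol (both C4 epimers), via vinylketene 20 (not isolated), via cyclobutenone 21 (not isolated), via dienylketene 22 (not isolated), via cyclohexadienone 23 (not isolated)
Conditions: hν (365 nm LED), degassed toluene (0.005 M), 0 °C; then 80 °C, dark
Reagents that add atoms: none
Why: Proposed new method: direct excitation of the diazo enone expels N2 while the vinyl group migrates from the carbonyl carbon (future C7) to the diazo carbon (future C4a) in a photo-Wolff rearrangement, giving vinylketene 20 (bond C4a–C5). The CH terminus of the tethered ynol ether attacks the central ketene carbon C7 and the oxygen-bearing alkyne carbon C8a bonds to C4a, an intramolecular [2+2] cycloaddition that closes ring C as the six-membered ring of the fused cyclobutenone 21. On warming, 4π electrocyclic opening of 21 breaks C4a–C7 to give dienylketene 22, in which the ring holds the vinyl and ketenyl groups cis on the C4a=C8a bond, and a thermal disrotatory 6π electrocyclisation (C6–C7) closes ring A as dienone 23, which tautomerises to the phenol. The closest known reaction type is the Danheiser benzannulation of α-diazo enones with alkoxy- and silyloxyalkynes, which is intermolecular; here the alkyne is tethered through its own oxygen and the diazo carbon carries the ring C chain. No new stereocentre results (the quaternary C4a of 21 is lost again), C2 is untouched because only its oxygen substituent reacts, and C4 stays a mixture. The vinyl shift must outrun 1,2-hydride shift from C4–H and carbene addition to the alkyne; unsensitised irradiation of the s-Z diazo ketone, favoured by the small vinyl group on the carbonyl, should make N2 loss and migration concerted. Regiochemistry of the [2+2] step should follow from ynol ether polarisation and from the C4–C3–C2–O1 tether, which allows only the fused mode, and 365 nm light should spare the aryl geranyl ether from photo-Claisen cleavage.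

Step 13
Reactants: 24 (2S)-4-(tert-butyldimethylsilyloxy)-2-[4-(geranyloxy)phenyl]chroman-7-ol (both C4 epimers)
Product: 25 (2S)-2-[4-(geranyloxy)phenyl]chroman-4,7-diol (both C4 epimers)
Conditions: Bu4NF, AcOH, THF, 0 °C
Reagents that add atoms: none
Why: Fluoride cleavage of the benzylic silyl ether, buffered with acetic acid; strong acid is avoided because it would ionise the p-hydroxybenzylic C4–O bond.

Step 14
Reactants: 25 (2S)-2-[4-(geranyloxy)phenyl]chroman-4,7-diol (both C4 epimers)
Product: 26 (2S)-2-[4-(geranyloxy)phenyl]-7-hydroxychroman-4-one
Conditions: MnO2, CH2Cl2, rt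
Reagents that add atoms: none
Why: MnO2 oxidation of a benzylic alcohol, selective for the activated C4 carbinol over the phenol, the alkenes and the allylic ether; both C4 epimers converge, and because the ketone appears under neutral conditions C2 is not exposed to base beside a carbonyl.

## Compound list

1 | 4'-hydroxyacetophenone | CC(=O)c1ccc(O)cc1 | starting material
2 | geranyl bromide, (2E)-1-bromo-3,7-dimethylocta-2,6-diene | CC(C)=CCC/C(C)=C/CBr | starting material
3 | 1-[4-(geranyloxy)phenyl]ethan-1-one | CC(C)=CCC/C(C)=C/COc1ccc(C(C)=O)cc1 | intermediate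
4 | methyl 3-[4-(geranyloxy)phenyl]-3-oxopropanoate | CC(C)=CCC/C(C)=C/COc1ccc(C(=O)CC(=O)OC)cc1 | intermediate
5 | methyl (3S)-3-[4-(geranyloxy)phenyl]-3-hydroxypropanoate | CC(C)=CCC/C(C)=C/COc1ccc([C@@H](O)CC(=O)OC)cc1 | intermediate
6 | (1S)-1-[4-(geranyloxy)phenyl]propane-1,3-diol | CC(C)=CCC/C(C)=C/COc1ccc([C@@H](O)CCO)cc1 | intermediate
7 | (1S)-1-[4-(geranyloxy)phenyl]-3-(triisopropylsilyloxy)propan-1-ol | CC(C)=CCC/C(C)=C/COc1ccc([C@@H](O)CCO[Si](C(C)C)(C(C)C)C(C)C)cc1 | intermediate
8 | trichloroethylene | ClC=C(Cl)Cl | starting material
9 | {(3S)-3-[(E)-1,2-dichloroethenyloxy]-3-[4-(geranyloxy)phenyl]propoxy}triisopropylsilane | CC(C)=CCC/C(C)=C/COc1ccc([C@@H](O/C(Cl)=C\Cl)CCO[Si](C(C)C)(C(C)C)C(C)C)cc1 | intermediate (formed in the flask, not isolated)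
10 | lithium acetylide of 11, {(3S)-3-[(lithioethynyl)oxy]-3-[4-(geranyloxy)phenyl]propoxy}triisopropylsilane | CC(C)=CCC/C(C)=C/COc1ccc([C@@H](OC#C[Li])CCO[Si](C(C)C)(C(C)C)C(C)C)cc1 | intermediate (formed in the flask, not isolated)
11 | {(3S)-3-(ethynyloxy)-3-[4-(geranyloxy)phenyl]propoxy}triisopropylsilane | CC(C)=CCC/C(C)=C/COc1ccc([C@@H](OC#C)CCO[Si](C(C)C)(C(C)C)C(C)C)cc1 | intermediate
12 | (3S)-3-(ethynyloxy)-3-[4-(geranyloxy)phenyl]propan-1-ol | CC(C)=CCC/C(C)=C/COc1ccc([C@@H](OC#C)CCO)cc1 | intermediate
13 | (3S)-3-(ethynyloxy)-3-[4-(geranyloxy)phenyl]propanal | CC(C)=CCC/C(C)=C/COc1ccc([C@@H](OC#C)CC=O)cc1 | intermediate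
14 | methyl vinyl ketone | CC(=O)C=C | starting material
15 | 1,1,1-trifluorohex-5-ene-2,4-dione | C=CC(=O)CC(=O)C(F)(F)F | intermediate (crude, not isolated)
16 | 1-diazobut-3-en-2-one | C=CC(=O)C=[N+]=[N-] | intermediate
17 | 1-diazo-1-lithiobut-3-en-2-one | C=CC(=O)C([Li])=[N+]=[N-] | intermediate (formed in the flask, not isolated)
18 | (7S)-4-diazo-7-(ethynyloxy)-7-[4-(geranyloxy)phenyl]-5-hydroxyhept-1-en-3-one, both C5 epimers | CC(C)=CCC/C(C)=C/COc1ccc([C@@H](OC#C)CC(O)C(=[N+]=[N-])C(=O)C=C)cc1 | intermediate
19 | (7S)-5-(tert-butyldimethylsilyloxy)-4-diazo-7-(ethynyloxy)-7-[4-(geranyloxy)phenyl]hept-1-en-3-one, both C5 epimers | CC(C)=CCC/C(C)=C/COc1ccc([C@@H](OC#C)CC(O[Si](C)(C)C(C)(C)C)C(=[N+]=[N-])C(=O)C=C)cc1 | intermediate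
20 | (5S)-3-(tert-butyldimethylsilyloxy)-2-ethenyl-5-(ethynyloxy)-5-[4-(geranyloxy)phenyl]pent-1-en-1-one (vinylketene), both C3 epimers | CC(C)=CCC/C(C)=C/COc1ccc([C@@H](OC#C)CC(O[Si](C)(C)C(C)(C)C)C(C=C)=C=O)cc1 | intermediate (formed in the flask, not isolated)
21 | (3S)-5-(tert-butyldimethylsilyloxy)-6-ethenyl-3-[4-(geranyloxy)phenyl]-2-oxabicyclo[4.2.0]oct-1(8)-en-7-one, mixture at C5 and C6 | CC(C)=CCC/C(C)=C/COc1ccc([C@@H]2CC(O[Si](C)(C)C(C)(C)C)C3(C=C)C(=O)C=C3O2)cc1 | intermediate (formed in the flask, not isolated)
22 | 2-{(2S)-4-(tert-butyldimethylsilyloxy)-5-ethenyl-2-[4-(geranyloxy)phenyl]-3,4-dihydro-2H-pyran-6-yl}ethen-1-one (dienylketene), both C4 epimers | CC(C)=CCC/C(C)=C/COc1ccc([C@@H]2CC(O[Si](C)(C)C(C)(C)C)C(C=C)=C(C=C=O)O2)cc1 | intermediate (formed in the flask, not isolated)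
23 | (2S)-4-(tert-butyldimethylsilyloxy)-2-[4-(geranyloxy)phenyl]-2,3,4,6-tetrahydro-7H-chromen-7-one, both C4 epimers | CC(C)=CCC/C(C)=C/COc1ccc([C@@H]2CC(O[Si](C)(C)C(C)(C)C)C3=CCC(=O)C=C3O2)cc1 | intermediate (formed in the flask, not isolated)
24 | (2S)-4-(tert-butyldimethylsilyloxy)-2-[4-(geranyloxy)phenyl]chroman-7-ol, both C4 epimers | CC(C)=CCC/C(C)=C/COc1ccc([C@@H]2CC(O[Si](C)(C)C(C)(C)C)c3ccc(O)cc3O2)cc1 | intermediate
25 | (2S)-2-[4-(geranyloxy)phenyl]chroman-4,7-diol, both C4 epimers | CC(C)=CCC/C(C)=C/COc1ccc([C@@H]2CC(O)c3ccc(O)cc3O2)cc1 | intermediate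
26 | (2S)-2-[4-(geranyloxy)phenyl]-7-hydroxychroman-4-one | CC(C)=CCC/C(C)=C/COc1ccc([C@@H]2CC(=O)c3ccc(O)cc3O2)cc1 | target

## Step count and uncertain steps

Total: 14 steps. Longest linear sequence: 13 steps (steps 1–8 and 10–14). Step 9 is a one-step branch.

**Step 12 (key step, proposed new method).** Several processes can divert it:
- hydride shift from C4–H to the carbene carbon, giving a silyl enol ether enone, if N2 loss is not concerted with vinyl migration;
- carbene addition to the alkyne;
- dipolar cycloaddition of the diazo group to the tethered ynol ether in the dark before irradiation;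
- intermolecular ketene reactions if the [2+2] closure is slow.

The fallback uses only established reaction types. It closes ring C on a purchased ring A, sets out from 5 and returns at 25.
- Aminolysis of 5 with MeNH(OMe)·HCl and i-PrMgCl gives (3S)-3-[4-(geranyloxy)phenyl]-3-hydroxy-N-methoxy-N-methylpropanamide F1.
- Commercial 3-bromo-4-iodophenol is silylated to (3-bromo-4-iodophenoxy)triisopropylsilane F2. Iodine–magnesium exchange with i-PrMgCl at −40 °C gives [2-bromo-4-(triisopropylsilyloxy)phenyl]magnesium chloride F3.
- Addition of F3 to F1 gives (3S)-1-[2-bromo-4-(triisopropylsilyloxy)phenyl]-3-[4-(geranyloxy)phenyl]-3-hydroxypropan-1-one F4.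
- NaBH4 reduction gives (1S)-3-[2-bromo-4-(triisopropylsilyloxy)phenyl]-1-[4-(geranyloxy)phenyl]propane-1,3-diol F5 as a mixture at C3.
- Intramolecular Ullmann etherification (CuI, monovalent copper, 1,10-phenanthroline, Cs2CO3, toluene, 110 °C) forms O1–C8a with retention at C2 and gives (2S)-2-[4-(geranyloxy)phenyl]-7-(triisopropylsilyloxy)chroman-4-ol F6.
- Bu4NF gives 25, which rejoins the route at step 14.

**Step 10.** The lithiated diazo ketone may enolise 13, after which the ynolate is lost by β-elimination. The vinyl ketone may polymerise anionically, and the lithium aldolate may close onto the enone by oxa-Michael addition. The fallback sets out from 16 and returns at 19. C-Silylation of 16 (t-BuMe2SiOTf, i-Pr2NEt) gives 1-(tert-butyldimethylsilyl)-1-diazobut-3-en-2-one F7. Fluoride-initiated addition of F7 to 13 (catalytic Bu4N Ph3SiF2, THF, −78 °C) should pass the silyl group from carbon to the new alkoxide. This gives 19 directly without a stoichiometric strong base and also bypasses step 11.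

**Step 6.** The silyl group may migrate from the primary to the secondary oxygen in the potassium alkoxide. The p-alkoxybenzylic ynol ether may ionise or undergo [3,3]-sigmatropic rearrangement on warming or on silica, with loss of material and of enantiomeric purity. The fallback avoids the alkoxide; it sets out from 7 and returns at 11. Formylation (acetic formic anhydride, pyridine) gives (1S)-1-[4-(geranyloxy)phenyl]-3-(triisopropylsilyloxy)propyl formate F8. Ramirez dibromo-olefination (CBr4, PPh3) gives {(3S)-3-(2,2-dibromoethenyloxy)-3-[4-(geranyloxy)phenyl]propoxy}triisopropylsilane F9. Treatment with n-BuLi (two equivalents, −78 °C) and then methanol gives 11.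

**Step 11.** The silyl triflate may activate the ynol ether as a Lewis acid, and the free hydroxyl of 18 may add to the vinyl ketone before it is capped. The fallback removes the isolated alcohol from the sequence. It sets out from 13 and 16 and returns at 19: the lithium aldolate of step 10 is trapped in the flask with t-BuMe2SiOTf at −78 °C, where the alkoxide is far more reactive than any other site. No new compound is made.

**Step 14.** The p-hydroxybenzylic alcohol may ionise on the oxidant surface to a quinone methide, leading to dehydration to the flav-3-ene and to oligomers, and the phenol itself may be oxidised. The fallback masks the phenol; it sets out from 25 and returns at 26. Selective phenol acetylation (Ac2O, Et3N, 0 °C) gives (2S)-2-[4-(geranyloxy)phenyl]-4-hydroxychroman-7-yl acetate F10. Dess–Martin oxidation gives (2S)-2-[4-(geranyloxy)phenyl]-4-oxochroman-7-yl acetate F11. Ammonolysis of the aryl acetate (NH3, MeOH, 0 °C) gives 26.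

## Further compounds

F1 | step 12 | (3S)-3-[4-(geranyloxy)phenyl]-3-hydroxy-N-methoxy-N-methylpropanamide | CC(C)=CCC/C(C)=C/COc1ccc([C@@H](O)CC(=O)N(C)OC)cc1
F2 | step 12 | (3-bromo-4-iodophenoxy)triisopropylsilane | CC(C)[Si](Oc1ccc(I)c(Br)c1)(C(C)C)C(C)C
F3 | step 12 | [2-bromo-4-(triisopropylsilyloxy)phenyl]magnesium chloride | CC(C)[Si](Oc1ccc([Mg]Cl)c(Br)c1)(C(C)C)C(C)C
F4 | step 12 | (3S)-1-[2-bromo-4-(triisopropylsilyloxy)phenyl]-3-[4-(geranyloxy)phenyl]-3-hydroxypropan-1-one | CC(C)=CCC/C(C)=C/COc1ccc([C@@H](O)CC(=O)c2ccc(O[Si](C(C)C)(C(C)C)C(C)C)cc2Br)cc1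
F5 | step 12 | (1S)-3-[2-bromo-4-(triisopropylsilyloxy)phenyl]-1-[4-(geranyloxy)phenyl]propane-1,3-diol, both C3 epimers | CC(C)=CCC/C(C)=C/COc1ccc([C@@H](O)CC(O)c2ccc(O[Si](C(C)C)(C(C)C)C(C)C)cc2Br)cc1
F6 | step 12 | (2S)-2-[4-(geranyloxy)phenyl]-7-(triisopropylsilyloxy)chroman-4-ol, both C4 epimers | CC(C)=CCC/C(C)=C/COc1ccc([C@@H]2CC(O)c3ccc(O[Si](C(C)C)(C(C)C)C(C)C)cc3O2)cc1
F7 | step 10 | 1-(tert-butyldimethylsilyl)-1-diazobut-3-en-2-one | C=CC(=O)C(=[N+]=[N-])[Si](C)(C)C(C)(C)C
F8 | step 6 | (1S)-1-[4-(geranyloxy)phenyl]-3-(triisopropylsilyloxy)propyl formate | CC(C)=CCC/C(C)=C/COc1ccc([C@@H](OC=O)CCO[Si](C(C)C)(C(C)C)C(C)C)cc1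
F9 | step 6 | {(3S)-3-(2,2-dibromoethenyloxy)-3-[4-(geranyloxy)phenyl]propoxy}triisopropylsilane | CC(C)=CCC/C(C)=C/COc1ccc([C@@H](OC=C(Br)Br)CCO[Si](C(C)C)(C(C)C)C(C)C)cc1
F0 | step 11 | none | none
F10 | step 14 | (2S)-2-[4-(geranyloxy)phenyl]-4-hydroxychroman-7-yl acetate, both C4 epimers | CC(C)=CCC/C(C)=C/COc1ccc([C@@H]2CC(O)c3ccc(OC(C)=O)cc3O2)cc1
F11 | step 14 | (2S)-2-[4-(geranyloxy)phenyl]-4-oxochroman-7-yl acetate | CC(C)=CCC/C(C)=C/COc1ccc([C@@H]2CC(=O)c3ccc(OC(C)=O)cc3O2)cc1
A1 | alternative 1 | (2S)-2-[4-(geranyloxy)phenyl]-7-(methoxymethoxy)-2,3,5,6-tetrahydro-4H-chromen-4-one | CC(C)=CCC/C(C)=C/COc1ccc([C@@H]2CC(=O)C3=C(C=C(OCOC)CC3)O2)cc1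
A2 | alternative 1 | 4-(methoxymethoxy)-2-(trimethylsilyloxy)-1-[1-(trimethylsilyloxy)ethenyl]cyclohexa-1,3-diene | C=C(O[Si](C)(C)C)C1=C(O[Si](C)(C)C)C=C(OCOC)CC1
A3 | alternative 1 | 4-(geranyloxy)benzaldehyde | CC(C)=CCC/C(C)=C/COc1ccc(C=O)cc1
A4 | alternative 2 | (2S,4S)-2-[4-(geranyloxy)phenyl]-7-(triisopropylsilyloxy)chroman-4-ol | CC(C)=CCC/C(C)=C/COc1ccc([C@@H]2C[C@H](O)c3ccc(O[Si](C(C)C)(C(C)C)C(C)C)cc3O2)cc1
A5 | alternative 2 | (1S,3S)-3-[2-bromo-4-(triisopropylsilyloxy)phenyl]-1-[4-(geranyloxy)phenyl]propane-1,3-diol | CC(C)=CCC/C(C)=C/COc1ccc([C@@H](O)C[C@H](O)c2ccc(O[Si](C(C)C)(C(C)C)C(C)C)cc2Br)cc1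
A6 | alternative 3 | (2S)-5-bromo-2-[4-(geranyloxy)phenyl]-7-(methoxymethoxy)chroman-4-one | CC(C)=CCC/C(C)=C/COc1ccc([C@@H]2CC(=O)c3c(Br)cc(OCOC)cc3O2)cc1
A7 | alternative 3 | 2-bromo-4-(methoxymethoxy)-6-(trimethylsilyl)phenyl trifluoromethanesulfonate | COCOc1cc(Br)c(OS(=O)(=O)C(F)(F)F)c([Si](C)(C)C)c1
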